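**Plan**

- Retrosynthesis: after global O-dealkylation, the C2–C3 bond of the flavanone dihydropyranone ring is cut, giving a diazoketone on C4a and an open aryl 4-(benzyloxy)benzyl ether on C8a. The 8,8'' biaryl bond is cut next (Suzuki–Miyaura), then ring C of the flavone (chalcone, aldol); both halves come from one iodophenol, 3.
- Forward order: ring C of the flavone half is made first, the 8,8'' biaryl bond second, and ring C of the flavanone half last, by intramolecular carbene C–H insertion.
- Enabling feature: C2 is a benzylic CH bonded to ring oxygen O1 and to the 4-oxygenated ring B, so in the open ether its C–H bond is hydridic. C3 is alpha to the C4 ketone and can be made an electrophilic carbene centre (reversed polarity). C3 and the C2–H bond stand 1,6 through C4, C4a, C8a and O1, and no five-membered insertion site exists.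
- Stereochemistry: C2 is the only stereocentre; it is set (S) in step 9 by a chiral dirhodium carboxylate that differentiates the two diastereotopic benzylic hydrogens, and it meets no base afterwards.

Key step: step 9

Assumption: the target structure defines only C2 (S). The 8,8'' axis, flanked by four ortho oxygens, is left undefined, so 10 to 12 are carried as racemates about the axis and 13 and 14 as the two 2S axial diastereomers, separable if a single one is wanted.

**Route**

Step 1
Reactants: 1 1-(2,4-dihydroxy-6-methoxyphenyl)ethan-1-one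
Product: 2 1-[4-(benzyloxy)-2-hydroxy-6-methoxyphenyl]ethan-1-one
Conditions: BnBr (1.05 equiv), K2CO3, acetone, reflux
Reagents that add atoms: benzyl bromide, BrCc1ccccc1
Why: Williamson etherification; the 4-OH (para to the acetyl group, not hydrogen-bonded) is more acidic and more nucleophilic than the chelated 2-OH, so monobenzylation should be selective.

Step 2
Reactants: 2 1-[4-(benzyloxy)-2-hydroxy-6-methoxyphenyl]ethan-1-one
Product: 3 1-[4-(benzyloxy)-2-hydroxy-3-iodo-6-methoxyphenyl]ethan-1-one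
Conditions: BnMe3N·ICl2 (1.0 equiv), CaCO3, CH2Cl2–MeOH, rt
Reagents that add atoms: benzyltrimethylammonium dichloroiodate, C[N+](C)(C)Cc1ccccc1.Cl[I-]Cl
Why: Electrophilic aromatic iodination; attack is expected at C3, ortho to the free phenol and para to the methoxy group, which is less hindered than C5 between two ether groups, and this fixes the later biaryl position next to the future ring oxygen.

Step 3
Reactants: 3 1-[4-(benzyloxy)-2-hydroxy-3-iodo-6-methoxyphenyl]ethan-1-one; 4 4-(benzyloxy)benzaldehyde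
Product: 5 (E)-1-[4-(benzyloxy)-2-hydroxy-3-iodo-6-methoxyphenyl]-3-[4-(benzyloxy)phenyl]prop-2-en-1-one
Conditions: KOH (50% aq), EtOH, rt
Reagents that add atoms: none
Why: Claisen–Schmidt aldol condensation of the methyl ketone with a non-enolisable aldehyde; E1cB dehydration should give the E-enone, and the aryl iodide and benzyl ethers are inert to hydroxide.

Step 4
Reactants: 5 (E)-1-[4-(benzyloxy)-2-hydroxy-3-iodo-6-methoxyphenyl]-3-[4-(benzyloxy)phenyl]prop-2-en-1-one
Product: 6 7-(benzyloxy)-2-[4-(benzyloxy)phenyl]-8-iodo-5-methoxy-4H-chromen-4-one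
Conditions: I2 (10 mol %), DMSO, 120 °C
Reagents that add atoms: none
Why: Iodine-catalysed oxidative cyclisation of a 2'-hydroxychalcone (oxa-Michael closure, then dehydrogenation with DMSO as terminal oxidant); the catalytic amount of iodine keeps the HI level low enough for the benzyl and methyl ethers.

Step 5
Reactants: 3 1-[4-(benzyloxy)-2-hydroxy-3-iodo-6-methoxyphenyl]ethan-1-one; 7 1-(benzyloxy)-4-(chloromethyl)benzene
Product: 8 1-[4-(benzyloxy)-2-{[4-(benzyloxy)phenyl]methoxy}-3-iodo-6-methoxyphenyl]ethan-1-one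
Conditions: K2CO3, n-Bu4NI (cat.), DMF, 60 °C
Reagents that add atoms: none
Why: Williamson O-alkylation of the hindered, chelated phenol by a reactive benzylic chloride under iodide catalysis; this places the future C2 with ring B on the future O1 as an open ether.

Step 6
Reactants: 8 1-[4-(benzyloxy)-2-{[4-(benzyloxy)phenyl]methoxy}-3-iodo-6-methoxyphenyl]ethan-1-one
Product: 9 1-[4-(benzyloxy)-2-{[4-(benzyloxy)phenyl]methoxy}-6-methoxy-3-(4,4,5,5-tetramethyl-1,3,2-dioxaborolan-2-yl)phenyl]ethan-1-one
Conditions: pinacolborane, PdCl2(MeCN)2 (2 mol %), SPhos (8 mol %), Et3N, 1,4-dioxane, 80 °C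
Reagents that add atoms: pinacolborane, CC1(C)OBOC1(C)C
Why: Palladium-catalysed Miyaura-type borylation with pinacolborane; the bulky dialkylbiarylphosphine is known to carry doubly ortho-substituted aryl halides through this reaction, and the ketone is not touched by pinacolborane under these conditions.

Step 7
Reactants: 6 7-(benzyloxy)-2-[4-(benzyloxy)phenyl]-8-iodo-5-methoxy-4H-chromen-4-one; 9 1-[4-(benzyloxy)-2-{[4-(benzyloxy)phenyl]methoxy}-6-methoxy-3-(4,4,5,5-tetramethyl-1,3,2-dioxaborolan-2-yl)phenyl]ethan-1-one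
Product: 10 8-[3-acetyl-6-(benzyloxy)-2-{[4-(benzyloxy)phenyl]methoxy}-4-methoxyphenyl]-7-(benzyloxy)-2-[4-(benzyloxy)phenyl]-5-methoxy-4H-chromen-4-one
Conditions: Pd2(dba)3 (2.5 mol %, zerovalent palladium), SPhos (10 mol %), K3PO4, toluene–H2O (10:1), 100 °C
Reagents that add atoms: none
Why: Suzuki–Miyaura cross-coupling; SPhos-ligated palladium is a known system for biaryls with four ortho substituents, the electron-poorer chromone C8–I bond should undergo oxidative addition readily, and the axis forms without stereocontrol.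

Step 8
Reactants: 10 8-[3-acetyl-6-(benzyloxy)-2-{[4-(benzyloxy)phenyl]methoxy}-4-methoxyphenyl]-7-(benzyloxy)-2-[4-(benzyloxy)phenyl]-5-methoxy-4H-chromen-4-one
Product: 12 8-[6-(benzyloxy)-2-{[4-(benzyloxy)phenyl]methoxy}-3-(2-diazoacetyl)-4-methoxyphenyl]-7-(benzyloxy)-2-[4-(benzyloxy)phenyl]-5-methoxy-4H-chromen-4-one, via trifluoroacetyl diketone 11 (not isolated)
Conditions: LiN(SiMe3)2, THF, −78 °C; CF3CO2CH2CF3; dilute aq HCl work-up; then MsN3, Et3N, H2O (1 equiv), MeCN, rt
Reagents that add atoms: 2,2,2-trifluoroethyl trifluoroacetate, O=C(OCC(F)(F)F)C(F)(F)F (its CF3CO group stays only in 11); methanesulfonyl azide, CS(=O)(=O)N=[N+]=[N-]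
Why: Detrifluoroacetylative (Danheiser-type) diazo transfer; the acetyl CH3 is the only enolisable site, its lithium enolate is trifluoroacetylated, and the activated 1,3-diketone takes the diazo group from the sulfonyl azide with loss of the trifluoroacetyl group.

Step 9
Reactants: 12 8-[6-(benzyloxy)-2-{[4-(benzyloxy)phenyl]methoxy}-3-(2-diazoacetyl)-4-methoxyphenyl]-7-(benzyloxy)-2-[4-(benzyloxy)phenyl]-5-methoxy-4H-chromen-4-one
Product: 13 (2S)-7-(benzyloxy)-8-{7-(benzyloxy)-2-[4-(benzyloxy)phenyl]-5-methoxy-4-oxo-4H-chromen-8-yl}-2-[4-(benzyloxy)phenyl]-5-methoxy-2,3-dihydro-4H-chromen-4-one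
Conditions: Rh2(PTTL)4 [dirhodium tetrakis(N-phthaloyl-tert-leucinate), divalent rhodium] (2 mol %, in the antipode that leads to the (2S)-flavanone), CH2Cl2, 4 Å molecular sieves, 0 °C to rt
Reagents that add atoms: none
Why: The dirhodium carboxylate extrudes N2 from 12 to give an electrophilic rhodium carbene at the future C3, which inserts through a concerted, asynchronous, hydride-transfer-like three-centre transition state into one C–H bond of the ArO–CH2–Ar' methylene and so forms the C2–C3 bond. The closest known reaction type is the rhodium-carboxylate-catalysed intramolecular C–H insertion of 2-alkoxyaryl diazoketones to chroman-4-ones, together with carbene insertion into C–H bonds of aryl benzyl ethers. The dihydropyranone ring closes through a six-membered transition state (C3, C4, C4a, C8a, O1, C2), a 1,6-insertion that is favoured here because the atom in the usual 1,5 position is the ether oxygen itself and the only C–H bond within reach is activated both by that oxygen and by the 4-alkoxyphenyl ring. C2 is set by catalyst control: the chiral phthalimido-carboxylate pocket should differentiate the two diastereotopic benzylic hydrogens, the sense of induction is to be confirmed on the simpler 2-(benzyloxy)phenyl diazomethyl ketone, and the remote biaryl axis is not expected to override it. The step needs site- and chemoselectivity over insertion into the methoxy group on the other ortho oxygen (future O5), over oxonium ylide formation at O1 followed by 1,2-shift of the benzyl group to a benzofuranone, and over O–H insertion of water; the first is secured by a methyl group (strong primary C–H) and not a benzyl group on that oxygen, the second by the weakly basic, doubly flanked aryl ether oxygen and a carboxylate-ligated carbene in a non-coordinating solvent, the third by molecular sieves, while every other benzyl ether lies beyond any cyclic transition state.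

Step 10
Reactants: 13 (2S)-7-(benzyloxy)-8-{7-(benzyloxy)-2-[4-(benzyloxy)phenyl]-5-methoxy-4-oxo-4H-chromen-8-yl}-2-[4-(benzyloxy)phenyl]-5-methoxy-2,3-dihydro-4H-chromen-4-one
Product: 14 (2S)-5,7-dihydroxy-8-[5,7-dihydroxy-2-(4-hydroxyphenyl)-4-oxo-4H-chromen-8-yl]-2-(4-hydroxyphenyl)-2,3-dihydro-4H-chromen-4-one
Conditions: BCl3 (excess), pentamethylbenzene, CH2Cl2, −78 °C then 0 °C; MeOH quench, aqueous work-up
Reagents that add atoms: none
Why: Lewis-acid dealkylation; BCl3 with pentamethylbenzene as a non-basic benzyl cation scavenger cleaves aryl benzyl ethers at low temperature, the two methoxy groups next to the C4 and C4'' carbonyls fall by chelation-assisted demethylation, and the cold, base-free medium should leave C2 untouched.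

**Compound list**

1 | 1-(2,4-dihydroxy-6-methoxyphenyl)ethan-1-one | CC(=O)c1c(O)cc(O)cc1OC | starting material
2 | 1-[4-(benzyloxy)-2-hydroxy-6-methoxyphenyl]ethan-1-one | CC(=O)c1c(O)cc(OCc2ccccc2)cc1OC | intermediate
3 | 1-[4-(benzyloxy)-2-hydroxy-3-iodo-6-methoxyphenyl]ethan-1-one | CC(=O)c1c(O)c(I)c(OCc2ccccc2)cc1OC | intermediate
4 | 4-(benzyloxy)benzaldehyde | O=Cc1ccc(OCc2ccccc2)cc1 | starting material
5 | (E)-1-[4-(benzyloxy)-2-hydroxy-3-iodo-6-methoxyphenyl]-3-[4-(benzyloxy)phenyl]prop-2-en-1-one | O=C(/C=C/c1ccc(OCc2ccccc2)cc1)c1c(O)c(I)c(OCc2ccccc2)cc1OC | intermediate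
6 | 7-(benzyloxy)-2-[4-(benzyloxy)phenyl]-8-iodo-5-methoxy-4H-chromen-4-one | COc1cc(OCc2ccccc2)c(I)c2oc(-c3ccc(OCc4ccccc4)cc3)cc(=O)c12 | intermediate
7 | 1-(benzyloxy)-4-(chloromethyl)benzene (4-(benzyloxy)benzyl chloride) | ClCc1ccc(OCc2ccccc2)cc1 | starting material
8 | 1-[4-(benzyloxy)-2-{[4-(benzyloxy)phenyl]methoxy}-3-iodo-6-methoxyphenyl]ethan-1-one | CC(=O)c1c(OCc2ccc(OCc3ccccc3)cc2)c(I)c(OCc2ccccc2)cc1OC | intermediate
9 | 1-[4-(benzyloxy)-2-{[4-(benzyloxy)phenyl]methoxy}-6-methoxy-3-(4,4,5,5-tetramethyl-1,3,2-dioxaborolan-2-yl)phenyl]ethan-1-one | CC(=O)c1c(OCc2ccc(OCc3ccccc3)cc2)c(B2OC(C)(C)C(C)(C)O2)c(OCc2ccccc2)cc1OC | intermediate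
10 | 8-[3-acetyl-6-(benzyloxy)-2-{[4-(benzyloxy)phenyl]methoxy}-4-methoxyphenyl]-7-(benzyloxy)-2-[4-(benzyloxy)phenyl]-5-methoxy-4H-chromen-4-one (racemic about the axis) | COc1cc(OCc2ccccc2)c(-c2c(OCc3ccc(OCc4ccccc4)cc3)c(C(C)=O)c(OC)cc2OCc2ccccc2)c2oc(-c3ccc(OCc4ccccc4)cc3)cc(=O)c12 | intermediate
11 | 1-[4-(benzyloxy)-3-{7-(benzyloxy)-2-[4-(benzyloxy)phenyl]-5-methoxy-4-oxo-4H-chromen-8-yl}-2-{[4-(benzyloxy)phenyl]methoxy}-6-methoxyphenyl]-4,4,4-trifluorobutane-1,3-dione (formed in the flask, not isolated) | COc1cc(OCc2ccccc2)c(-c2c(OCc3ccc(OCc4ccccc4)cc3)c(C(=O)CC(=O)C(F)(F)F)c(OC)cc2OCc2ccccc2)c2oc(-c3ccc(OCc4ccccc4)cc3)cc(=O)c12 | intermediate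
12 | 8-[6-(benzyloxy)-2-{[4-(benzyloxy)phenyl]methoxy}-3-(2-diazoacetyl)-4-methoxyphenyl]-7-(benzyloxy)-2-[4-(benzyloxy)phenyl]-5-methoxy-4H-chromen-4-one | COc1cc(OCc2ccccc2)c(-c2c(OCc3ccc(OCc4ccccc4)cc3)c(C(=O)C=[N+]=[N-])c(OC)cc2OCc2ccccc2)c2oc(-c3ccc(OCc4ccccc4)cc3)cc(=O)c12 | intermediate
13 | (2S)-7-(benzyloxy)-8-{7-(benzyloxy)-2-[4-(benzyloxy)phenyl]-5-methoxy-4-oxo-4H-chromen-8-yl}-2-[4-(benzyloxy)phenyl]-5-methoxy-2,3-dihydro-4H-chromen-4-one | O=C1C[C@@H](c2ccc(OCc3ccccc3)cc2)Oc2c1c(OC)cc(OCc1ccccc1)c2-c1c(OCc3ccccc3)cc(OC)c2c(=O)cc(-c3ccc(OCc4ccccc4)cc3)oc12 | intermediate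
14 | (2S)-5,7-dihydroxy-8-[5,7-dihydroxy-2-(4-hydroxyphenyl)-4-oxo-4H-chromen-8-yl]-2-(4-hydroxyphenyl)-2,3-dihydro-4H-chromen-4-one (CNP0339995.1) | O=C1C[C@@H](c2ccc(O)cc2)Oc2c1c(O)cc(O)c2-c1c(O)cc(O)c2c(=O)cc(-c3ccc(O)cc3)oc12 | target

**Step count**

Total: 10 steps. Longest linear sequence: 8 steps (1, 2, 5, 6, 7, 8, 9, 10; the branch 1, 2, 3, 4, 7, 8, 9, 10 is equally long).

**Steps most likely to fail**

Step 9. The ether oxygen O1 may attack the carbene, and the resulting oxonium ylide may undergo 1,2-shift of the benzyl group (ring contraction in place of insertion); discrimination between the two diastereotopic hydrogens may also be poor. The fallback builds the stereocentre by a C2–aryl bond instead and sets out from 10. The 4-(benzyloxy)benzyl ether, a para-alkoxybenzyl ether, would be cleaved selectively with CF3CO2H and anisole in CH2Cl2 at 0 °C to give the 2'-hydroxyacetophenone F1. Condensation with N,N-dimethylformamide dimethyl acetal at 100 °C would give the enaminone F2, and aqueous HCl in CH2Cl2 would close it to the chromone F3. Asymmetric conjugate addition of 4-(benzyloxy)phenylboronic acid, catalysed by Pd(OCOCF3)2 (divalent palladium) and a chiral tert-butyl pyridine-oxazoline ligand (the enantiomer that delivers 2S) with NH4PF6 in ClCH2CH2Cl–H2O at 60 °C, would come back to the route at 13. The 2-aryl chromone of the flavone half is a beta,beta-disubstituted acceptor and should not compete.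

Step 7. Transmetalation and reductive elimination at an axis with four ortho substituents may be slow, so that protodeboronation of the electron-rich boronate wins; the borylation of step 6 may likewise end in protodeiodination. The fallback sets out from 8 and avoids both steps. Ullmann reductive homocoupling with copper powder (Cu) in DMF at 150 °C would give the symmetric biaryl diketone F4. One of its two 4-(benzyloxy)benzyl ethers would be cleaved statistically (CF3CO2H, anisole, CH2Cl2, −20 °C, stopped at partial conversion, with recycling) to give the monophenol F5. O-Acylation with 4-(benzyloxy)benzoyl chloride (pyridine, DMAP) would give the aryl ester F6. Baker–Venkataraman rearrangement (KOH, pyridine, 50 °C), in which only the acetyl group ortho to the ester can take the acyl group intramolecularly, would give the 1,3-diketone F7. Cyclodehydration (NaOAc, AcOH, 100 °C) would come back to the route at 10.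

Step 10. The Lewis acid may ionise the C2–O1 bond, so that the ring opens through a para-alkoxybenzyl cation and recloses with loss of configurational purity at C2; cleavage of the two chelated methyl ethers may also stay incomplete. The fallback sets out from 13 and separates the two dealkylations. Hydrogenolysis (H2, palladium on carbon (Pd/C), EtOAc–MeOH, rt) would remove the four benzyl groups under neutral conditions and give the 5,5''-di-O-methyl tetraphenol F8. Chelation-controlled demethylation of the two methoxy groups next to the carbonyls with MgI2 etherate (THF, 50 °C) would come back to the route at 14.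

**Further compounds**

F1 | step 9 | 8-[3-acetyl-6-(benzyloxy)-2-hydroxy-4-methoxyphenyl]-7-(benzyloxy)-2-[4-(benzyloxy)phenyl]-5-methoxy-4H-chromen-4-one | COc1cc(OCc2ccccc2)c(-c2c(O)c(C(C)=O)c(OC)cc2OCc2ccccc2)c2oc(-c3ccc(OCc4ccccc4)cc3)cc(=O)c12
F2 | step 9 | 8-{6-(benzyloxy)-3-[(E)-3-(dimethylamino)prop-2-enoyl]-2-hydroxy-4-methoxyphenyl}-7-(benzyloxy)-2-[4-(benzyloxy)phenyl]-5-methoxy-4H-chromen-4-one | COc1cc(OCc2ccccc2)c(-c2c(O)c(C(=O)/C=C/N(C)C)c(OC)cc2OCc2ccccc2)c2oc(-c3ccc(OCc4ccccc4)cc3)cc(=O)c12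
F3 | step 9 | 7-(benzyloxy)-8-{7-(benzyloxy)-2-[4-(benzyloxy)phenyl]-5-methoxy-4-oxo-4H-chromen-8-yl}-5-methoxy-4H-chromen-4-one | O=c1ccoc2c1c(OC)cc(OCc1ccccc1)c2-c1c(OCc3ccccc3)cc(OC)c2c(=O)cc(-c3ccc(OCc4ccccc4)cc3)oc12
F4 | step 7 | 1,1'-[6,6'-bis(benzyloxy)-2,2'-bis{[4-(benzyloxy)phenyl]methoxy}-4,4'-dimethoxy-[1,1'-biphenyl]-3,3'-diyl]di(ethan-1-one) | CC(=O)c1c(OCc2ccc(OCc3ccccc3)cc2)c(-c2c(OCc3ccccc3)cc(OC)c(C(C)=O)c2OCc2ccc(OCc3ccccc3)cc2)c(OCc2ccccc2)cc1OC
F5 | step 7 | 1,1'-[6,6'-bis(benzyloxy)-2-{[4-(benzyloxy)phenyl]methoxy}-2'-hydroxy-4,4'-dimethoxy-[1,1'-biphenyl]-3,3'-diyl]di(ethan-1-one) | CC(=O)c1c(OCc2ccc(OCc3ccccc3)cc2)c(-c2c(OCc3ccccc3)cc(OC)c(C(C)=O)c2O)c(OCc2ccccc2)cc1OC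
F6 | step 7 | 3,3'-diacetyl-6,6'-bis(benzyloxy)-2'-{[4-(benzyloxy)phenyl]methoxy}-4,4'-dimethoxy-[1,1'-biphenyl]-2-yl 4-(benzyloxy)benzoate | CC(=O)c1c(OCc2ccc(OCc3ccccc3)cc2)c(-c2c(OCc3ccccc3)cc(OC)c(C(C)=O)c2OC(=O)c2ccc(OCc3ccccc3)cc2)c(OCc2ccccc2)cc1OC
F7 | step 7 | 1-[3'-acetyl-6,6'-bis(benzyloxy)-2'-{[4-(benzyloxy)phenyl]methoxy}-2-hydroxy-4,4'-dimethoxy-[1,1'-biphenyl]-3-yl]-3-[4-(benzyloxy)phenyl]propane-1,3-dione | CC(=O)c1c(OCc2ccc(OCc3ccccc3)cc2)c(-c2c(OCc3ccccc3)cc(OC)c(C(=O)CC(=O)c3ccc(OCc4ccccc4)cc3)c2O)c(OCc2ccccc2)cc1OC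
F8 | step 10 | (2S)-7-hydroxy-8-[7-hydroxy-2-(4-hydroxyphenyl)-5-methoxy-4-oxo-4H-chromen-8-yl]-2-(4-hydroxyphenyl)-5-methoxy-2,3-dihydro-4H-chromen-4-one | O=C1C[C@@H](c2ccc(O)cc2)Oc2c1c(OC)cc(O)c2-c1c(O)cc(OC)c2c(=O)cc(-c3ccc(O)cc3)oc12
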